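Retrosynthesis: each tertiary carbinol is traced back through a spiro-oxirane to a 4-benzylidene oxolane. The cuts then follow in this order: the C3–C4 bond of both oxolanes, the 5,5'-biaryl bond, and the O1–C5 ether bond of each half.
Enabling feature: each oxolane reads O1, C2(aryl), C3(CH2OH), C4(OH)(CH2Ar), C5. The C3–CH2OH pair next to C2–O1 is a masked terminal oxirane, and C4–CH2Ar, reached through O1–C5, is a masked 3-arylpropargyl ether. The two rings are one and the same unit, attached to the biaryl by opposite ends: ring A by its C2 aryl, ring B by its C4 benzyl aryl.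
Forward: vanillin and 5-bromovanillin each give an epoxy alcohol and a propargyl bromide. Crosswise etherification gives two isomeric bromo halves, one is borylated, and Suzuki coupling joins the chain. Only then do both oxolanes close together (Ti(III) epoxide opening, 5-exo-dig); the two spiro-oxiranes made afterwards are transient.
Stereochemistry: C2 comes from Sharpless kinetic resolution with D-(−)-DIPT. C3 is set from C2 in the radical ring closure (2,3-trans). C4 is set by epoxidation anti to the silylated C3 arm, and the C4–O bond is kept in the hydrogenolysis.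
Key step: step 17
Remark: oxolane numbering (O1, C2–C5) is used throughout. Benzylidene geometry and the benzylic oxirane CH centres are left undefined because step 20 erases both. Joining two enantioenriched halves should move residual minor enantiomer into a separable diastereomer.

Step 1
Reactants: 1 vanillin
Product: 2 4-(benzyloxy)-3-methoxybenzaldehyde
Conditions: BnBr, K2CO3, DMF, rt
Reagents that add atoms: benzyl bromide, BrCc1ccccc1
Why: Williamson O-alkylation of the phenoxide masks the acidic phenol as a benzyl ether that tolerates Grignard, organolithium, Pd, Ti(III) and dioxirane chemistry and is removed in the late hydrogenolysis.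

Step 2
Reactants: 2 4-(benzyloxy)-3-methoxybenzaldehyde; 3 vinylmagnesium bromide
Product: 4 rac-1-[4-(benzyloxy)-3-methoxyphenyl]prop-2-en-1-ol
Conditions: THF, −78 → 0 °C; aq NH4Cl
Reagents that add atoms: vinylmagnesium bromide (3), C=C[Mg]Br
Why: Grignard 1,2-addition to the aryl aldehyde brings in the future C3 and CH2OH carbons; the carbinol centre forms racemic and is resolved in step 3.

Step 3
Reactants: 4 rac-1-[4-(benzyloxy)-3-methoxyphenyl]prop-2-en-1-ol
Product: 5 (R)-[4-(benzyloxy)-3-methoxyphenyl][(2S)-oxiran-2-yl]methanol (erythro)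
Conditions: Ti(OiPr)4 (0.2 equiv), D-(−)-DIPT (0.25 equiv), anhydrous TBHP (0.45 equiv), 4 Å MS, CH2Cl2, −20 °C
Reagents that add atoms: tert-butyl hydroperoxide, CC(C)(C)OO
Why: Sharpless kinetic-resolution epoxidation, in which the (S)-allylic alcohol is the fast-reacting enantiomer with D-(−)-DIPT and gives the erythro epoxy alcohol (its carbinol descriptor becomes R only through CIP ranking), so limiting oxidant should deliver the future C2 centre enantioenriched and leave the (R)-alcohol behind.

Step 4
Reactants: 6 5-bromovanillin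
Product: 7 4-(benzyloxy)-3-bromo-5-methoxybenzaldehyde
Conditions: BnBr, K2CO3, DMF, 40 °C
Reagents that add atoms: benzyl bromide, BrCc1ccccc1
Why: Williamson O-alkylation as in step 1; the flanked phenoxide is still nucleophilic enough for benzyl bromide on gentle warming.

Step 5
Reactants: 7 4-(benzyloxy)-3-bromo-5-methoxybenzaldehyde; 3 vinylmagnesium bromide
Product: 8 rac-1-[4-(benzyloxy)-3-bromo-5-methoxyphenyl]prop-2-en-1-ol
Conditions: THF, −78 → 0 °C; aq NH4Cl
Reagents that add atoms: vinylmagnesium bromide (3), C=C[Mg]Br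
Why: Grignard 1,2-addition to the aldehyde is far faster than any bromine–magnesium exchange at an electron-rich aryl bromide at this temperature.

Step 6
Reactants: 8 rac-1-[4-(benzyloxy)-3-bromo-5-methoxyphenyl]prop-2-en-1-ol
Product: 9 (R)-[4-(benzyloxy)-3-bromo-5-methoxyphenyl][(2S)-oxiran-2-yl]methanol (erythro)
Conditions: Ti(OiPr)4 (0.2 equiv), D-(−)-DIPT (0.25 equiv), anhydrous TBHP (0.45 equiv), 4 Å MS, CH2Cl2, −20 °C
Reagents that add atoms: tert-butyl hydroperoxide, CC(C)(C)OO
Why: Sharpless kinetic-resolution epoxidation with the same sense as in step 3, since the remote ring bromine does not alter the carbinol environment that the titanium tartrate recognises.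

Step 7
Reactants: 2 4-(benzyloxy)-3-methoxybenzaldehyde; 10 Ohira–Bestmann reagent (dimethyl (1-diazo-2-oxopropyl)phosphonate)
Product: 11 1-(benzyloxy)-4-ethynyl-2-methoxybenzene
Conditions: K2CO3, MeOH, rt
Reagents that add atoms: Ohira–Bestmann reagent (10), COP(=O)(OC)C(=[N+]=[N-])C(C)=O
Why: Ohira–Bestmann alkynylation (Seyferth–Gilbert type), in which methanolysis frees the diazomethylphosphonate anion, this olefinates the aldehyde, and loss of N2 with a 1,2-shift gives the terminal alkyne whose new carbon becomes C4.

Step 8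
Reactants: 11 1-(benzyloxy)-4-ethynyl-2-methoxybenzene; 12 formaldehyde (as paraformaldehyde)
Product: 14 3-[4-(benzyloxy)-3-methoxyphenyl]prop-2-yn-1-ol, via lithium acetylide 13 (not isolated)
Conditions: n-BuLi, THF, −78 °C; then (CH2O)n, −78 °C → rt; aq NH4Cl
Reagents that add atoms: formaldehyde (12), C=O
Why: Acetylide hydroxymethylation, in which the alkyne proton is by far the most acidic site and the lithium acetylide adds to formaldehyde to install the carbon that becomes C5.

Step 9
Reactants: 14 3-[4-(benzyloxy)-3-methoxyphenyl]prop-2-yn-1-ol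
Product: 15 1-(benzyloxy)-4-(3-bromoprop-1-yn-1-yl)-2-methoxybenzene
Conditions: CBr4, PPh3, CH2Cl2, 0 °C
Reagents that add atoms: carbon tetrabromide, BrC(Br)(Br)Br
Why: Appel bromination replaces the primary propargylic hydroxyl by SN2 displacement of the oxyphosphonium group under neutral conditions that leave alkyne and benzyl ether alone.

Step 10
Reactants: 7 4-(benzyloxy)-3-bromo-5-methoxybenzaldehyde; 10 Ohira–Bestmann reagent
Product: 16 2-(benzyloxy)-1-bromo-5-ethynyl-3-methoxybenzene
Conditions: K2CO3, MeOH, rt
Reagents that add atoms: Ohira–Bestmann reagent (10), COP(=O)(OC)C(=[N+]=[N-])C(C)=O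
Why: Ohira–Bestmann alkynylation as in step 7; the mild carbonate/methanol medium does not affect the aryl bromide.

Step 11
Reactants: 16 2-(benzyloxy)-1-bromo-5-ethynyl-3-methoxybenzene; 12 formaldehyde (as paraformaldehyde)
Product: 18 3-[4-(benzyloxy)-3-bromo-5-methoxyphenyl]prop-2-yn-1-ol, via bromoaryl lithium acetylide 17 (not isolated)
Conditions: LDA (1.05 equiv), THF, −78 °C; then (CH2O)n, −78 °C → rt; aq NH4Cl
Reagents that add atoms: formaldehyde (12), C=O
Why: Acetylide hydroxymethylation with a non-nucleophilic amide base, which removes only the alkyne proton and avoids the bromine–lithium exchange that an alkyllithium would cause.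

Step 12
Reactants: 18 3-[4-(benzyloxy)-3-bromo-5-methoxyphenyl]prop-2-yn-1-ol
Product: 19 2-(benzyloxy)-1-bromo-5-(3-bromoprop-1-yn-1-yl)-3-methoxybenzene
Conditions: CBr4, PPh3, CH2Cl2, 0 °C
Reagents that add atoms: carbon tetrabromide, BrC(Br)(Br)Br
Why: Appel bromination as in step 9, selective for the sp3 C–OH bond and without effect on the aryl bromide.

Step 13
Reactants: 9 bromoaryl epoxy alcohol; 15 guaiacyl propargyl bromide
Product: 20 half A, (2S)-2-[(R)-[4-(benzyloxy)-3-bromo-5-methoxyphenyl]({3-[4-(benzyloxy)-3-methoxyphenyl]prop-2-yn-1-yl}oxy)methyl]oxirane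
Conditions: NaH (added last to both partners), n-Bu4NI (cat.), THF/DMF, −10 → 0 °C
Reagents that add atoms: none
Why: Williamson etherification in which the alkoxide is trapped as it forms by a very reactive propargylic bromide in a cold aprotic medium, which should hold back Payne migration and oxirane opening; no bond at the carbinol centre is broken, so its configuration is retained.

Step 14
Reactants: 5 guaiacyl epoxy alcohol; 19 bromoaryl propargyl bromide
Product: 21 half B, (2S)-2-[(R)-[4-(benzyloxy)-3-methoxyphenyl]({3-[4-(benzyloxy)-3-bromo-5-methoxyphenyl]prop-2-yn-1-yl}oxy)methyl]oxirane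
Conditions: NaH (added last to both partners), n-Bu4NI (cat.), THF/DMF, −10 → 0 °C
Reagents that add atoms: none
Why: Williamson etherification as in step 13; only the sp3 bromide is displaced, which gives the constitutional isomer of 20 with the aryl bromide on the alkyne side.

Step 15
Reactants: 21 half B
Product: 22 half B pinacol boronate (Bpin in place of Br; benzylic ether carbon R, oxirane S)
Conditions: B2pin2, Pd(dppf)Cl2 (cat.), KOAc, 1,4-dioxane, 80 °C
Reagents that add atoms: bis(pinacolato)diboron, CC1(C)OB(OC1(C)C)B1OC(C)(C)C(C)(C)O1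
Why: Miyaura borylation (oxidative addition into Ar–Br, acetate-assisted transmetalation with the diboron), whose weak base spares the oxirane and propargyl ether and does not promote homocoupling.

Step 16
Reactants: 20 half A; 22 half B pinacol boronate
Product: 23 5,5'-biaryl bis(epoxy propargyl ether) (both benzylic ether carbons R, both oxiranes S)
Conditions: Pd(OAc)2/SPhos (cat.), K3PO4, toluene/H2O, 60 °C
Reagents that add atoms: none
Why: Suzuki–Miyaura coupling with a bulky electron-rich biarylphosphine suited to two electron-rich partners that each carry one ortho benzyloxy group, at a temperature the oxiranes and alkynes should survive; with only two ortho substituents the new axis rotates freely and adds no stereoelement.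

Step 17
Reactants: 23 5,5'-biaryl bis(epoxy propargyl ether)
Product: 25 biaryl bis[(2S,3R)-2-aryl-4-benzylidene-3-(hydroxymethyl)oxolane] (tetra-O-benzyl diol; alkene geometry open), via bis(chlorotitanocene alkoxide) 24 (not isolated)
Conditions: Cp2TiCl2 (6 equiv), Zn dust, THF, rt (green Cp2TiCl); added slowly to 23 in degassed THF at high dilution, rt; cold dilute HCl
Reagents that add atoms: none
Why: Cp2TiCl coordinates each terminal oxirane and breaks its internal C–O bond by single-electron transfer, which gives at both sites the more substituted, secondary β-titanoxy radical at the future C3 and erases the oxirane CH centre. Each radical attacks the near alkyne carbon that it reaches through C2–O1–C5, so ring A and ring B (each O1–C2–C3–C4–C5) both close by 5-exo-dig C3–C4 bond formation; the α-aryl vinyl radicals are then quenched by hydrogen abstraction from THF or by capture with further Ti(III) and protonolysis, and acid work-up of the titanium alkoxide 24 frees the two CH2OH groups. The closest known reaction type is the titanocene(III)-mediated reductive opening and 5-exo cyclization of epoxy allyl or propargyl ethers to 3-(hydroxymethyl)oxolanes, familiar from furanoid lignan work, here simply run at two sites that the biaryl holds apart. The only new stereocentres are the two C3 atoms, each controlled by its neighbouring C2 centre: in the chair-like 5-exo transition state the C2 aryl sits pseudo-equatorial and the CH2OTi arm on the radical carbon turns away from it, which should give the 2,3-trans (2S,3R) rings. The selectivity required is ring closure ahead of Ti(III) capture of the C3 radical (deoxygenation or plain reduction), and it is secured by the aryl-conjugated alkyne as a fast acceptor, by the ether oxygen in the tether and by slow addition of the reductant at high dilution. Benzyl ethers, methyl ethers and the biaryl do not react with Ti(III).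

Step 18
Reactants: 25 bis(benzylidene oxolane) diol
Product: 26 bis(tert-butyldimethylsilyl ether) of 25
Conditions: TBSCl, imidazole, DMF, rt
Reagents that add atoms: tert-butyldimethylsilyl chloride, CC(C)(C)[Si](C)(C)Cl
Why: Standard imidazole-promoted silylation of the two primary alcohols removes any hydroxyl direction of the oxidant and enlarges the C3 arm so that it shields one face of the adjacent alkene.

Step 19
Reactants: 26 bis(silyl ether)
Product: 27 bis(spiro-oxirane) bis(silyl ether) (C4 S in both rings, oxirane oxygen trans to the C3 arm; benzylic oxirane CH open)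
Conditions: DMDO (acetone solution, 2.5 equiv), CH2Cl2, −40 → −20 °C; volatiles removed cold, used crude
Reagents that add atoms: dimethyldioxirane, CC1(C)OO1
Why: Dimethyldioxirane epoxidation is concerted and acid-free, as the easily ionised p-alkoxyphenyl oxirane demands, and oxygen should reach each electron-rich trisubstituted alkene on the face opposite the neighbouring CH2OTBS arm (pushed pseudo-axial by allylic strain), which sets C4.

Step 20
Reactants: 27 bis(spiro-oxirane) bis(silyl ether)
Product: 28 bis(silyl ether) of the target (both rings 2S,3R,4S; four free phenols, two tertiary alcohols)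
Conditions: H2 (1 atm), 10% Pd/C, solid NaHCO3, EtOAc, rt; stopped at 6 equiv H2
Reagents that add atoms: none
Why: Catalytic hydrogenolysis cleaves the benzylic C–O bond of each aryl oxirane and the four phenolic benzyl ethers while the C4–O bonds stay intact, so C4 keeps its configuration; the buffered aprotic medium and the stop at calculated uptake protect the slower-reacting benzylic C2–O1 bonds.

Step 21
Reactants: 28 bis(silyl ether) of the target
Product: 29 CNP0269573.1
Conditions: NH4F, MeOH, 50 °C
Reagents that add atoms: none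
Why: Fluoride-driven desilylation of the two primary TBS ethers under nearly neutral conditions gives only volatile by-products, should not ionise the p-hydroxybenzylic C2–O1 bonds, and touches no stereocentre.

Compound list
1 | vanillin | COc1cc(C=O)ccc1O | starting material
2 | 4-(benzyloxy)-3-methoxybenzaldehyde | COc1cc(C=O)ccc1OCc1ccccc1 | intermediate
3 | vinylmagnesium bromide | C=C[Mg]Br | starting material
4 | rac-1-[4-(benzyloxy)-3-methoxyphenyl]prop-2-en-1-ol | COc1cc(C(O)C=C)ccc1OCc1ccccc1 | intermediate
5 | (R)-[4-(benzyloxy)-3-methoxyphenyl][(2S)-oxiran-2-yl]methanol | O[C@H](c1ccc(OCc2ccccc2)c(OC)c1)[C@@H]1CO1 | intermediate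
6 | 5-bromovanillin | COc1cc(C=O)cc(Br)c1O | starting material
7 | 4-(benzyloxy)-3-bromo-5-methoxybenzaldehyde | COc1cc(C=O)cc(Br)c1OCc1ccccc1 | intermediate
8 | rac-1-[4-(benzyloxy)-3-bromo-5-methoxyphenyl]prop-2-en-1-ol | COc1cc(C(O)C=C)cc(Br)c1OCc1ccccc1 | intermediate
9 | (R)-[4-(benzyloxy)-3-bromo-5-methoxyphenyl][(2S)-oxiran-2-yl]methanol | O[C@H](c1cc(OC)c(OCc2ccccc2)c(Br)c1)[C@@H]1CO1 | intermediate
10 | Ohira–Bestmann reagent, dimethyl (1-diazo-2-oxopropyl)phosphonate | COP(=O)(OC)C(=[N+]=[N-])C(C)=O | starting material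
11 | 1-(benzyloxy)-4-ethynyl-2-methoxybenzene | C#Cc1ccc(OCc2ccccc2)c(OC)c1 | intermediate
12 | formaldehyde (used as paraformaldehyde) | C=O | starting material
13 | lithium acetylide of 11 | [Li]C#Cc1ccc(OCc2ccccc2)c(OC)c1 | intermediate (not isolated)
14 | 3-[4-(benzyloxy)-3-methoxyphenyl]prop-2-yn-1-ol | OCC#Cc1ccc(OCc2ccccc2)c(OC)c1 | intermediate
15 | 1-(benzyloxy)-4-(3-bromoprop-1-yn-1-yl)-2-methoxybenzene | BrCC#Cc1ccc(OCc2ccccc2)c(OC)c1 | intermediate
16 | 2-(benzyloxy)-1-bromo-5-ethynyl-3-methoxybenzene | C#Cc1cc(OC)c(OCc2ccccc2)c(Br)c1 | intermediate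
17 | lithium acetylide of 16 | [Li]C#Cc1cc(OC)c(OCc2ccccc2)c(Br)c1 | intermediate (not isolated)
18 | 3-[4-(benzyloxy)-3-bromo-5-methoxyphenyl]prop-2-yn-1-ol | OCC#Cc1cc(OC)c(OCc2ccccc2)c(Br)c1 | intermediate
19 | 2-(benzyloxy)-1-bromo-5-(3-bromoprop-1-yn-1-yl)-3-methoxybenzene | BrCC#Cc1cc(OC)c(OCc2ccccc2)c(Br)c1 | intermediate
20 | half A, epoxy propargyl ether with bromine on the carbinol aryl (ether carbon R, oxirane S) | COc1cc(C#CCO[C@H](c2cc(OC)c(OCc3ccccc3)c(Br)c2)[C@@H]2CO2)ccc1OCc1ccccc1 | intermediate
21 | half B, epoxy propargyl ether with bromine on the alkyne aryl (ether carbon R, oxirane S) | COc1cc(C#CCO[C@H](c2ccc(OCc3ccccc3)c(OC)c2)[C@@H]2CO2)cc(Br)c1OCc1ccccc1 | intermediate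
22 | half B pinacol boronate | COc1cc(C#CCO[C@H](c2ccc(OCc3ccccc3)c(OC)c2)[C@@H]2CO2)cc(B2OC(C)(C)C(C)(C)O2)c1OCc1ccccc1 | intermediate
23 | 5,5'-biaryl bis(epoxy propargyl ether) | COc1cc(C#CCO[C@H](c2cc(OC)c(OCc3ccccc3)c(-c3cc(C#CCO[C@H](c4ccc(OCc5ccccc5)c(OC)c4)[C@@H]4CO4)cc(OC)c3OCc3ccccc3)c2)[C@@H]2CO2)ccc1OCc1ccccc1 | intermediate
24 | bis(chlorotitanocene alkoxide) of 25 (Cp drawn σ-bonded) | COc1cc(C=C2CO[C@H](c3cc(OC)c(OCc4ccccc4)c(-c4cc(C=C5CO[C@H](c6ccc(OCc7ccccc7)c(OC)c6)[C@H]5CO[Ti](Cl)(C6C=CC=C6)C6C=CC=C6)cc(OC)c4OCc4ccccc4)c3)[C@H]2CO[Ti](Cl)(C3C=CC=C3)C3C=CC=C3)ccc1OCc1ccccc1 | intermediate (not isolated)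
25 | biaryl bis[(2S,3R)-2-aryl-4-benzylidene-3-(hydroxymethyl)oxolane], tetra-O-benzyl | COc1cc(C=C2CO[C@H](c3cc(OC)c(OCc4ccccc4)c(-c4cc(C=C5CO[C@H](c6ccc(OCc7ccccc7)c(OC)c6)[C@H]5CO)cc(OC)c4OCc4ccccc4)c3)[C@H]2CO)ccc1OCc1ccccc1 | intermediate
26 | bis(TBS ether) of 25 | COc1cc(C=C2CO[C@H](c3cc(OC)c(OCc4ccccc4)c(-c4cc(C=C5CO[C@H](c6ccc(OCc7ccccc7)c(OC)c6)[C@H]5CO[Si](C)(C)C(C)(C)C)cc(OC)c4OCc4ccccc4)c3)[C@H]2CO[Si](C)(C)C(C)(C)C)ccc1OCc1ccccc1 | intermediate
27 | bis(spiro-oxirane) bis(TBS ether), oxirane O trans to the C3 arm in both rings | COc1cc(C2[C@@]3(O2)CO[C@H](c2cc(OC)c(OCc4ccccc4)c(-c4cc(C5[C@@]6(O5)CO[C@H](c5ccc(OCc7ccccc7)c(OC)c5)[C@H]6CO[Si](C)(C)C(C)(C)C)cc(OC)c4OCc4ccccc4)c2)[C@H]3CO[Si](C)(C)C(C)(C)C)ccc1OCc1ccccc1 | intermediate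
28 | bis(TBS ether) of the target, both rings (2S,3R,4S) | COc1cc(C[C@@]2(O)CO[C@H](c3cc(OC)c(O)c(-c4cc(C[C@@]5(O)CO[C@H](c6ccc(O)c(OC)c6)[C@H]5CO[Si](C)(C)C(C)(C)C)cc(OC)c4O)c3)[C@H]2CO[Si](C)(C)C(C)(C)C)ccc1O | intermediate
29 | CNP0269573.1, 5,5'-linked bis-oxolane lignan dimer, both rings (2S,3R,4S): aryl and OH on one face, CH2OH and benzyl on the other | COc1cc(C[C@@]2(O)CO[C@H](c3cc(OC)c(O)c(-c4cc(C[C@@]5(O)CO[C@H](c6ccc(O)c(OC)c6)[C@H]5CO)cc(OC)c4O)c3)[C@H]2CO)ccc1O | target

Total step count: 21.
Longest linear sequence: 12 steps (6 → 7 → 16 → 18 → 19 → 21 → 22 → 23 → 25 → 26 → 27 → 28 → 29).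

Steps most likely to fail

Step 17. The C3 radical at one of the two sites may be captured by Ti(III) before ring closure. Any loss of 2,3-trans selectivity also counts twice in a twofold event, so doubly correct material is eroded statistically. The fallback closes the rings before the biaryl bond is made. It sets out from 20 and 21, and each half is treated on its own with Cp2TiCl in THF; aryl bromides are inert to it. This gives the bromoaryl benzylidene oxolane from half A F1 and the isomeric bromobenzylidene oxolane from half B F2, each purified as a monomer. Miyaura borylation converts F2 into the oxolane pinacol boronate F3, and Suzuki–Miyaura coupling of F1 with F3 comes back to the route at 25.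

Step 19. Facial selectivity may be poor at one or both benzylidenes. The p-alkoxyphenyl oxirane may also ionise, with skeletal rearrangement or solvolysis, before it can be reduced. The fallback replaces the labile oxirane by a stable diol. It sets out from 26, where catalytic OsO4/NMO dihydroxylation uses a bulkier oxidant that should discriminate the faces more strongly. The product is the chromatographable bis(4-hydroxy-4-[aryl(hydroxy)methyl]oxolane) tetraol F4, so diastereomers can be removed at this stage. Ac2O/pyridine acylates only the secondary benzylic hydroxyls to give the bis(benzylic acetate) F5. Hydrogenolysis over Pd/C then removes the benzylic acetates together with the four benzyl ethers and comes back to the route at 28.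

Step 20. Over-reduction by hydrogenolysis of the benzylic C2–O1 bonds may set in once the phenols are free, and Pd-induced isomerisation of the oxiranes may compete with their reductive opening. The fallback separates the two reductions. It sets out from crude 27, and LiEt3BH in THF at 0 °C delivers hydride by SN2 attack at the less substituted, benzylic oxirane carbon. This gives the tetra-O-benzyl bis(tertiary alcohol) bis(silyl ether) F6, which is stable and can be purified. A short transfer hydrogenolysis (Pd/C, 1,4-cyclohexadiene) then has to remove only the fast-cleaving phenolic benzyl ethers and comes back to the route at 28.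

Further compounds
F1 | step 17 | [(2S,3R)-2-[4-(benzyloxy)-3-bromo-5-methoxyphenyl]-4-[4-(benzyloxy)-3-methoxybenzylidene]oxolan-3-yl]methanol | COc1cc(C=C2CO[C@H](c3cc(OC)c(OCc4ccccc4)c(Br)c3)[C@H]2CO)ccc1OCc1ccccc1
F2 | step 17 | [(2S,3R)-2-[4-(benzyloxy)-3-methoxyphenyl]-4-[4-(benzyloxy)-3-bromo-5-methoxybenzylidene]oxolan-3-yl]methanol | COc1cc(C=C2CO[C@H](c3ccc(OCc4ccccc4)c(OC)c3)[C@H]2CO)cc(Br)c1OCc1ccccc1
F3 | step 17 | pinacol boronate of F2 (Bpin in place of Br) | COc1cc(C=C2CO[C@H](c3ccc(OCc4ccccc4)c(OC)c3)[C@H]2CO)cc(B2OC(C)(C)C(C)(C)O2)c1OCc1ccccc1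
F4 | step 19 | tetra-O-benzyl bis(TBS ether) tetraol, C4 tertiary OH trans to the C3 arm, benzylic CHOH open | COc1cc(C(O)[C@@]2(O)CO[C@H](c3cc(OC)c(OCc4ccccc4)c(-c4cc(C(O)[C@@]5(O)CO[C@H](c6ccc(OCc7ccccc7)c(OC)c6)[C@H]5CO[Si](C)(C)C(C)(C)C)cc(OC)c4OCc4ccccc4)c3)[C@H]2CO[Si](C)(C)C(C)(C)C)ccc1OCc1ccccc1
F5 | step 19 | bis(benzylic acetate) of F4 | COc1cc(C(OC(C)=O)[C@@]2(O)CO[C@H](c3cc(OC)c(OCc4ccccc4)c(-c4cc(C(OC(C)=O)[C@@]5(O)CO[C@H](c6ccc(OCc7ccccc7)c(OC)c6)[C@H]5CO[Si](C)(C)C(C)(C)C)cc(OC)c4OCc4ccccc4)c3)[C@H]2CO[Si](C)(C)C(C)(C)C)ccc1OCc1ccccc1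
F6 | step 20 | tetra-O-benzyl bis(TBS ether) of the target, both rings (2S,3R,4S) | COc1cc(C[C@@]2(O)CO[C@H](c3cc(OC)c(OCc4ccccc4)c(-c4cc(C[C@@]5(O)CO[C@H](c6ccc(OCc7ccccc7)c(OC)c6)[C@H]5CO[Si](C)(C)C(C)(C)C)cc(OC)c4OCc4ccccc4)c3)[C@H]2CO[Si](C)(C)C(C)(C)C)ccc1OCc1ccccc1
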